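The constants used here were set for the occasion; no experiment stands behind them.

Take what stays: the sum of initiator and living end holds at 0.200 mM in amber and in ochre, for no step consumes a living end.

- amber: free monomer 20 mM; protic impurity 20.0 mM; initiator 1 mol%; time 50 min
- ochre: free monomer 20 mM; protic impurity 10.0 mM; initiator 1 mol%; time 50 min

- which of the two ends with the longer chains by the average number of monomer units in a chain (chains begun, living or dead) ("neither" if they lie within 10%) (amber / ochre / neither)
- average number of monomer units in a chain (chains begun, living or dead) at the end, amber
- average number of monomer units in a chain (chains begun, living or dead) at the end, ochre

- the average divides the monomer in chains by the number of chains begun, living and dead together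
- run time (amber): 50 min

Reckon on a clock of your own. Define exposure as c(free monomer) summed over time: initiation and growth are both first order in free monomer, so exposure is their common clock. On it a chain waits a mean start lag, the exposure spent before its initiator reacts, 14.9 M·s. Once chains begun approach the charge, average length is then close to one plus 0.66 M⁻¹ s⁻¹ times the difference of exposure and lag.

Get exposure two ways. First, freeze protic impurity at its charge and the chains at full count: in amber free monomer then decays pseudo-first-order at 0.0115 min⁻¹, giving 45.6 M·s. Second, keep protic impurity frozen, let free monomer fall in a straight line and set its loss equal to the quenched part plus the part in chains, with the length rule above: amber's exposure comes to 48.6 M·s, larger than the first.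

The first way cheats. It grants full chains from the start, yet the mean life of initiator at the charged free monomer is 12.4 min, a quarter of the run.

Keep the second. By this reckoning 3.84% of amber's initiator remains, so the lag rule may stand, and amber's length comes to about 23.3. Ochre drains at 0.00972 min⁻¹, reaches 50.4 M·s and gives 24.4. That gap of 5.00% is less than the margin, so expect neither.

The forecast says neither, with 24.7 for amber and 25.9 for ochre, both above this reckoning, holding that “chains begun equal initiator consumed”.

Amber ends at 24.7 and ochre at 25.9: neither. Amber keeps 62.6% of its free monomer at 50.0 min, and a straight line to that amount gives an exposure of 48.8 M·s; with the lag, the length rule turns this into 23.3, less than amber's computed length.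

    protic impurity + free monomer → quenched substrate (k1 = 0.0030 M⁻¹ s⁻¹)
    free monomer + living end → monomer in chains + living end, rate k2*[living end]*[free monomer] (k2 = 0.66 M⁻¹ s⁻¹)
    free monomer + initiator → living end + monomer in chains (k3 = 0.067 M⁻¹ s⁻¹)

Now charge amber with a quarter of the initiator, 0.25 mol%. The same lag and balance give 26.3; the flask gives 27.5, with 78.5% of its free monomer left.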